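**Strategy.** The seven-membered ring is cut into a five-carbon piece (C7–C6–C5–C1–C10; C6 bears the ester oxygen, C1 the angular methyl) and the two-carbon piece C8–C9. A rhodium-catalysed [5+2] cycloaddition of a ring-fused vinylcyclopropane with 1-trimethylsilylpropyne forms C7–C8 and C9–C10 in one operation. It exploits the 1,3-relationship of C5 and C10 across the quaternary C1: these three atoms are stored as the cyclopropane of a bicyclo[3.1.0]hexane (ring A plus C10) whose C5 carries the C6=C7 silyl enol ether, so C1 is set beforehand by CBS reduction and hydroxyl-directed cyclopropanation. Desilylation, conjugation, reduction, isopropyl addition at C4 and Mitsunobu esterification complete the target.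

Key step: step 7

Remarks on the chemistry:
- Locants follow the carbon skeleton of the target. C1 is the ring-fusion carbon with the C15 methyl; C2 and C3 are the CH2 groups of ring A (cyclopentane); C4 is the carbinol carbon with the isopropyl group; C5 is the ring-fusion CH; C6 carries the ester oxygen; C7=C8 is the alkene (C14 methyl on C8); C9 and C10 are the CH2 groups of ring B (cycloheptene). β is the face of the C15 methyl, α the opposite face.
- Assumption: hydride adds to the C6 carbonyl of the ring B enone from the α-face, anti to the axial C15 methyl, so the C6 oxygen is inverted once, in the last step.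
- 2-Bromo-3-methylcyclopent-2-en-1-one, 1-trimethylsilylpropyne and 4-methoxybenzoic acid are taken as commercial.

Step 1
Reactants: 1 2-bromo-3-methylcyclopent-2-en-1-one
Product: 2 (1R)-2-bromo-3-methylcyclopent-2-en-1-ol
Conditions: (S)-2-methyl-CBS-oxazaborolidine (10 mol %), BH3·SMe2, THF, −20 °C; MeOH quench
Reagents that add atoms: none
Why: Corey–Bakshi–Shibata reduction, in which the bromoalkenyl arm acts as the large group so that the (S)-oxazaborolidine delivers hydride to one carbonyl face and sets the carbinol centre (future C4) as R; this temporary centre steers step 2 and is erased in step 3.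

Step 2
Reactants: 2 (1R)-2-bromo-3-methylcyclopent-2-en-1-ol
Product: 3 (1R,2R,5R)-1-bromo-5-methylbicyclo[3.1.0]hexan-2-ol
Conditions: Et2Zn, CH2I2, CH2Cl2, 0 °C to rt
Reagents that add atoms: diiodomethane, ICI
Why: Furukawa-type Simmons–Smith cyclopropanation in which the zinc alkoxide delivers the methylene (future C10) to the alkene face syn to the hydroxyl, which fixes the quaternary C1 and C5 in one absolute sense.

Step 3
Reactants: 3 (1R,2R,5R)-1-bromo-5-methylbicyclo[3.1.0]hexan-2-ol
Product: 4 (1R,5R)-1-bromo-5-methylbicyclo[3.1.0]hexan-2-one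
Conditions: Dess–Martin periodinane, CH2Cl2, rt
Reagents that add atoms: none
Why: Dess–Martin oxidation of the secondary alcohol under neutral conditions should give the C4 ketone without touching the bromocyclopropane, whose two centres now carry all the stereochemical information.

Step 4
Reactants: 4 (1R,5R)-1-bromo-5-methylbicyclo[3.1.0]hexan-2-one
Product: 5 (1R,5R)-1-bromo-5-methylspiro[bicyclo[3.1.0]hexane-2,2'-[1,3]dioxolane]
Conditions: 1,2-bis(trimethylsilyloxy)ethane, TMSOTf (5 mol %), CH2Cl2, −78 to −20 °C
Reagents that add atoms: 1,2-bis(trimethylsilyloxy)ethane, C[Si](C)(C)OCCO[Si](C)(C)C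
Why: Noyori ketalisation masks the C4 carbonyl at low temperature so that it survives the organolithium and hydride steps and cannot form a 1,3-dicarbonyl with C6 once that carbon becomes a ketone.

Step 5
Reactants: 5 (1R,5R)-1-bromo-5-methylspiro[bicyclo[3.1.0]hexane-2,2'-[1,3]dioxolane]
Product: 7 1-[(1S,5R)-5-methylspiro[bicyclo[3.1.0]hexane-2,2'-[1,3]dioxolan]-1-yl]ethan-1-one, via cyclopropyllithium 6 (not isolated)
Conditions: t-BuLi (2.1 equiv), Et2O, −78 °C; then N-methoxy-N-methylacetamide, −78 to 0 °C; H2O
Reagents that add atoms: N-methoxy-N-methylacetamide, CC(=O)N(C)OC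
Why: Bromine–lithium exchange gives a bridgehead cyclopropyllithium that cannot invert (retention at C5), and a single acylation by the Weinreb amide installs C6 and C7 as an acetyl group.

Step 6
Reactants: 7 1-[(1S,5R)-5-methylspiro[bicyclo[3.1.0]hexane-2,2'-[1,3]dioxolan]-1-yl]ethan-1-one
Product: 8 tert-butyl(dimethyl)({1-[(1S,5R)-5-methylspiro[bicyclo[3.1.0]hexane-2,2'-[1,3]dioxolan]-1-yl]ethenyl}oxy)silane
Conditions: TBSOTf, Et3N, CH2Cl2, −78 to 0 °C
Reagents that add atoms: tert-butyldimethylsilyl trifluoromethanesulfonate, CC(C)(C)[Si](C)(C)OS(=O)(=O)C(F)(F)F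
Why: Soft enolisation and O-silylation can occur only at the acetyl methyl because C5 is quaternary, so a single silyl enol ether (C6=C7) results and completes the vinylcyclopropane.

Step 7
Reactants: 8 tert-butyl(dimethyl)({1-[(1S,5R)-5-methylspiro[bicyclo[3.1.0]hexane-2,2'-[1,3]dioxolan]-1-yl]ethenyl}oxy)silane; 9 trimethyl(prop-1-yn-1-yl)silane
Product: 10 bicyclic silyl dienol ether (C5=C6 with OSi(t-Bu)Me2 on C6; C8=C9 with CH3 on C8 and SiMe3 on C9; C4 ethylene ketal; C1 as in the target)
Conditions: [Rh(CO)2Cl]2 (5 mol %), 9 (3 equiv), 1,2-dichloroethane, 80 °C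
Reagents that add atoms: none
Why: [Rh(CO)2Cl]2 (monovalent rhodium) adds oxidatively into the C5–C10 bond of the vinylcyclopropane, whose vinyl group is the C6=C7 silyl enol ether, to give a σ-alkyl/π-allyl rhodacycle; the alkyne then inserts so that its methyl-bearing carbon (C8) bonds to C7, and C(sp2)–C(sp3) reductive elimination joins C9 to C10. The closest known reaction type is the Wender intermolecular [5+2] cycloaddition of substituted vinylcyclopropanes with alkynes under the same catalyst. Ring B (C5–C6–C7–C8–C9–C10–C1) is closed as a metal-mediated [5+2] cycloaddition, both new σ-bonds being formed on rhodium through an eight-membered rhodacycle and not by a polar exo or endo closure. No stereocentre is created: C1 keeps the configuration set in step 2 because its bonds to C5 and C10 are not touched, and C5 becomes sp2. The step needs cleavage of C5–C10 instead of C5–C1, secured by the quaternary C1 (insertion occurs at the unhindered CH2, and the resulting Rh–CH2 group has no β-hydrogen), and it needs one alkyne orientation, secured by the bulky SiMe3 group, which stays distal to the first-formed C7–C8 bond and so ends on C9. The dioxolane keeps the C4 carbonyl silent throughout.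

Step 8
Reactants: 10 bicyclic silyl dienol ether
Product: 13 trans-fused enone (C6 ketone; C7=C8 with CH3 on C8; C4 ethylene ketal; H-5 α; 15-CH3 β), via vinylsilane ketone 11 (not isolated), via allylsilane enone 12 (not isolated)
Conditions: n-Bu4NF·3H2O (2.5 equiv), THF, 0 °C to rt
Reagents that add atoms: none
Why: Fluoride cleaves the silyl enol ether and the enolate should be protonated at C5 anti to the C15 methyl (H-5 α, trans fusion), after which the basic medium moves C8=C9 into conjugation through the C7 dienolate and fluoride cleaves the now allylic C9–Si bond (vinylogous α-silyl ketone), a sequence of known desilylation and β,γ-to-α,β enone isomerisation steps.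

Step 9
Reactants: 13 trans-fused enone
Product: 14 6β-allylic alcohol (C4 ethylene ketal; C7=C8; H-5 α; 15-CH3 β)
Conditions: i-Bu2AlH (1.2 equiv), CH2Cl2, −78 °C; aq. potassium sodium tartrate
Reagents that add atoms: none
Why: 1,2-Reduction of the enone by the bulky aluminium hydride should occur from the α-face, anti to the axial C15 methyl that is 1,3 to C6, giving the 6β-alcohol, which is the C6 epimer needed for inversion in step 12.

Step 10
Reactants: 14 6β-allylic alcohol
Product: 15 6β-hydroxy-4-ketone (C4 ketone; C7=C8; H-5 α; 15-CH3 β)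
Conditions: PPTS (0.2 equiv), THF/H2O (4:1), 45 °C
Reagents that add atoms: water, O
Why: Mild acid-catalysed ketal hydrolysis unmasks the C4 ketone, the weak acid being chosen to spare the allylic alcohol and the C5 centre.

Step 11
Reactants: 15 6β-hydroxy-4-ketone
Product: 16 (1S,4R,5S,6R)-dauc-7-ene-4,6-diol (4β-OH; 4α-isopropyl; 6β-OH)
Conditions: i-PrMgCl (4 equiv), anhydrous CeCl3 (4 equiv), THF, −78 to −40 °C; aq. NH4Cl
Reagents that add atoms: isopropylmagnesium chloride, CC(C)[Mg]Cl
Why: Imamoto organocerium addition (non-basic, so neither enolisation at C5 nor hydride transfer) should bring the isopropyl group to the ring A ketone from the α-face, anti to both the adjacent C5–C6 bond and the C15 methyl, which places the new tertiary hydroxyl β (4R).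

Step 12
Reactants: 16 (1S,4R,5S,6R)-dauc-7-ene-4,6-diol; 17 4-methoxybenzoic acid
Product: 18 [(3R,3aS,4S,8aS)-3-hydroxy-6,8a-dimethyl-3-(propan-2-yl)-1,2,3,3a,4,7,8,8a-octahydroazulen-4-yl] 4-methoxybenzoate (CNP0327211.1)
Conditions: PPh3, DIAD, toluene, 0 °C to rt
Reagents that add atoms: none
Why: Mitsunobu esterification activates only the secondary allylic C6 hydroxyl (the tertiary C4 hydroxyl is inert), and the anisate should displace the oxyphosphonium with inversion from the open α-face, turning 6β-OH into the 6α-ester (6S) of the target.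

**Compound list**

1 | 2-bromo-3-methylcyclopent-2-en-1-one | O=C1CCC(C)=C1Br | starting material
2 | (1R)-2-bromo-3-methylcyclopent-2-en-1-ol | O[C@@H]1CCC(C)=C1Br | intermediate
3 | (1R,2R,5R)-1-bromo-5-methylbicyclo[3.1.0]hexan-2-ol | C1[C@@]3(C)CC[C@@H](O)[C@@]13Br | intermediate
4 | (1R,5R)-1-bromo-5-methylbicyclo[3.1.0]hexan-2-one | C1[C@@]3(C)CCC(=O)[C@@]13Br | intermediate
5 | (1R,5R)-1-bromo-5-methylspiro[bicyclo[3.1.0]hexane-2,2'-[1,3]dioxolane] | C1[C@@]3(C)CCC4(OCCO4)[C@@]13Br | intermediate
6 | cyclopropyllithium: 5 with lithium in place of bromine, configuration retained | C1[C@@]3(C)CCC4(OCCO4)[C@@]13[Li] | intermediate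
7 | 1-[(1S,5R)-5-methylspiro[bicyclo[3.1.0]hexane-2,2'-[1,3]dioxolan]-1-yl]ethan-1-one | C1[C@@]3(C)CCC4(OCCO4)[C@@]13C(C)=O | intermediate
8 | tert-butyl(dimethyl)({1-[(1S,5R)-5-methylspiro[bicyclo[3.1.0]hexane-2,2'-[1,3]dioxolan]-1-yl]ethenyl}oxy)silane | C1[C@@]3(C)CCC4(OCCO4)[C@@]13C(=C)O[Si](C)(C)C(C)(C)C | intermediate
9 | trimethyl(prop-1-yn-1-yl)silane | CC#C[Si](C)(C)C | starting material
10 | bicyclic silyl dienol ether: C5=C6 (6-OSi(t-Bu)Me2), C8=C9 (8-CH3, 9-SiMe3), C4 ethylene ketal, C1 as in the target | CC(C)(C)[Si](C)(C)OC2=C3C4(OCCO4)CC[C@]3(C)CC([Si](C)(C)C)=C(C)C2 | intermediate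
11 | vinylsilane ketone: C6 ketone, C8=C9 (8-CH3, 9-SiMe3), C4 ethylene ketal, H-5 α, 15-CH3 β | O=C2CC(C)=C([Si](C)(C)C)C[C@@]3(C)CCC4(OCCO4)[C@H]23 | intermediate
12 | allylsilane enone: C6 ketone, C7=C8 (8-CH3), 9-SiMe3 (C9 epimers), C4 ethylene ketal | O=C2C=C(C)C([Si](C)(C)C)C[C@@]3(C)CCC4(OCCO4)[C@H]23 | intermediate
13 | trans-fused enone: C6 ketone, C7=C8 (8-CH3), C4 ethylene ketal, H-5 α, 15-CH3 β | O=C2C=C(C)CC[C@@]3(C)CCC4(OCCO4)[C@H]23 | intermediate
14 | 6β-allylic alcohol: as 13 with 6β-OH in place of the ketone | O[C@@H]2C=C(C)CC[C@@]3(C)CCC4(OCCO4)[C@H]23 | intermediate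
15 | 6β-hydroxy-4-ketone: C4 ketone, 6β-OH, C7=C8, H-5 α, 15-CH3 β | O[C@@H]2C=C(C)CC[C@@]3(C)CCC(=O)[C@H]23 | intermediate
16 | (1S,4R,5S,6R)-dauc-7-ene-4,6-diol (4β-OH, 4α-isopropyl, 6β-OH) | O[C@@H]2C=C(C)CC[C@@]3(C)CC[C@@](O)(C(C)C)[C@H]23 | intermediate
17 | 4-methoxybenzoic acid | COc1ccc(cc1)C(=O)O | starting material
18 | [(3R,3aS,4S,8aS)-3-hydroxy-6,8a-dimethyl-3-(propan-2-yl)-1,2,3,3a,4,7,8,8a-octahydroazulen-4-yl] 4-methoxybenzoate | COc1ccc(C(=O)O[C@H]2C=C(C)CC[C@@]3(C)CC[C@@](O)(C(C)C)[C@H]23)cc1 | target

**Total step count:** 12. **Longest linear sequence:** 12 steps (1 to 18).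

**Steps most likely to fail**

1. Step 7. Alkyne insertion at the congested rhodacycle (fully substituted C5, neopentyl-type C10, silyl-substituted internal alkyne) may be too slow, so that the catalyst decays or the alkyne inserts in the wrong orientation. Fallback, from 8 back to 13: the same vinylcyclopropane 8 is combined with unhindered ethyne (1 atm, [Rh(CO)2Cl]2, 1,2-dichloroethane, 60 °C) to give the methyl-free cycloadduct F1. Treatment with n-Bu4NF and then DBU gives the conjugated cyclohept-2-enone F2, any unconjugated isomer being recycled through DBU. Me2CuLi with TMSCl then adds the C14 methyl to C8 and traps the enolate as the trimethylsilyl enol ether F3. Saegusa–Ito dehydrogenation with Pd(OAc)2 in MeCN returns to enone 13 with the double bond fixed at C7=C8. Here the methyl group and the alkene position come from conjugate addition and dehydrogenation instead of from the alkyne.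

2. Step 8. The double bond may settle as a thermodynamic mixture of the conjugated 7-ene and the 8-ene instead of moving fully into conjugation. Fallback, from 13 (as its mixture with the 8-ene isomer F4) back to 13: the mixture is hydrogenated (H2, Pd/C, EtOAc) to the saturated ketone F5 (both C8 epimers). Dehydrogenation with IBX (DMSO/toluene, 70 °C) can introduce only C7=C8, because C5 has no hydrogen-bearing β-carbon (C1 and C4 are fully substituted), so the regiochemistry is set kinetically and not by equilibrium.

3. Step 12. The activated, axial C6 oxyphosphonium may undergo E2 loss with the antiperiplanar H-5, or ionise as an allyl cation and scramble, instead of being displaced with inversion. Fallback, from 16 back to 18: MnO2 (CH2Cl2) oxidises only the allylic C6 alcohol to the hydroxy enone F6. Me4NBH(OAc)3 (MeCN/AcOH, −20 °C) is bound by the 4β-hydroxyl and delivers hydride intramolecularly to the β-face of C6 (Evans–Saksena anti-1,3-diol reduction), giving the 6α-alcohol F7. 4-Methoxybenzoyl chloride, pyridine and DMAP then acylate the secondary alcohol selectively to give 18. Here C6 is set by directed reduction and the ester is made with retention.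

**Further compounds**

F1 | step 7 | ethyne cycloadduct: silyl dienol ether as 10 but with H on C8 and C9 | CC(C)(C)[Si](C)(C)OC2=C3C4(OCCO4)CC[C@]3(C)CC=CC2
F2 | step 7 | conjugated cyclohept-2-enone lacking the C8 methyl (C6 ketone, C7=C8, C4 ethylene ketal, trans-fused) | O=C2C=CCC[C@@]3(C)CCC4(OCCO4)[C@H]23
F3 | step 7 | trimethylsilyl enol ether (C6=C7) of the 8-methyl ketone (C8 epimers) | C[Si](C)(C)OC2=CC(C)CC[C@@]3(C)CCC4(OCCO4)[C@H]23
F4 | step 8 | 8-ene isomer of 13 (C6 ketone, C8=C9) | O=C2CC(C)=CC[C@@]3(C)CCC4(OCCO4)[C@H]23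
F5 | step 8 | saturated ketone (C6 ketone, 8-CH3 as both epimers, C4 ethylene ketal) | O=C2CC(C)CC[C@@]3(C)CCC4(OCCO4)[C@H]23
F6 | step 12 | hydroxy enone: 4β-hydroxy-4α-isopropyl, C6 ketone, C7=C8 | O=C2C=C(C)CC[C@@]3(C)CC[C@@](O)(C(C)C)[C@H]23
F7 | step 12 | (1S,4R,5S,6S)-dauc-7-ene-4,6-diol (6α-OH; 6-epimer of 16) | O[C@H]2C=C(C)CC[C@@]3(C)CC[C@@](O)(C(C)C)[C@H]23
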